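A direct plan would build a carbamate-differentiated spermine linearly from 4-aminobutan-1-ol by two reductive aminations, through the N-protected 4-oxobutyl aldehyde A1 to the Boc/Cbz-differentiated tetraamine A2. It would then free two nitrogens, acylate both with the benzyl-protected cinnamic acid A3 and hydrogenate. Its weakest steps would be:
- the alcohol oxidation to A1 and its reductive amination, since the amino aldehyde would be unstable and the new secondary amine could be alkylated twice;
- the carbamate protection and removal on nitrogen, which would add steps only to tell four nitrogens apart;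
- the aldol–elimination–saponification sequence to A3, which would create an alkene that the last step erases.

With the backbone numbered from the free NH2 (N1) to the terminal amide nitrogen (N14), the route cuts the tetramethylene chain itself: the C8–C9 and C9–N10 bonds, with C9 supplied by formaldehyde. Because N5 is a non-basic tertiary amide and N10 a basic secondary amine, C6–C9 maps onto a but-2-yne-1,4-diyl unit. A CuBr-catalysed alkyne–formaldehyde–amine Mannich coupling joins an N5-propargyl amide (carrying N1 and the N5 acyl group) to an N10-benzyl amine (carrying the N14 acyl group) in one operation. The acylation pattern is thereby settled on two simple 1,3-diamines, no amino aldehyde or orthogonal carbamate set is needed, and one hydrogenation removes the alkyne and every benzyl-type group.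

Key step: step 5

Assumption: the target is achiral, so no stereocentre has to be set; it is taken as the free base and handled under argon because the catechols oxidise in air.

Step 1
Reactants: 1 3-(3,4-dihydroxyphenyl)propanoic acid (dihydrocaffeic acid)
Product: 3 3-[3,4-bis(benzyloxy)phenyl]propanoic acid, via benzyl ester 2 (not isolated)
Conditions: BnBr (3.5 equiv), K2CO3 (4 equiv), DMF, 60 °C, N2; then 2 M aq NaOH, MeOH/THF, 60 °C; 1 M HCl to pH 2, filter
Reagents that add atoms: benzyl bromide, BrCc1ccccc1; sodium hydroxide, [Na+].[OH-]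
Why: Williamson O-alkylation of both phenols and the carboxylate followed by saponification of the benzyl ester should leave the hydroxide-stable aryl benzyl ethers in place and deliver the acid on acidification.

Step 2
Reactants: 4 prop-2-yn-1-amine (propargylamine); 5 benzyl (3-bromopropyl)carbamate
Product: 6 benzyl {3-[(prop-2-yn-1-yl)amino]propyl}carbamate
Conditions: 4 (5 equiv), K2CO3 (1.5 equiv), MeCN, 45 °C; excess 4 removed by evaporation
Reagents that add atoms: none
Why: SN2 N-alkylation of a primary amine by a primary bromide, in which the fivefold excess of the volatile amine should suppress dialkylation and the carbamate N–H is not nucleophilic under carbonate.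

Step 3
Reactants: 3 3-[3,4-bis(benzyloxy)phenyl]propanoic acid; 6 benzyl {3-[(prop-2-yn-1-yl)amino]propyl}carbamate
Product: 8 benzyl {3-[{3-[3,4-bis(benzyloxy)phenyl]propanoyl}(prop-2-yn-1-yl)amino]propyl}carbamate, via acid chloride 7 (not isolated)
Conditions: 3, (COCl)2 (1.2 equiv), DMF (cat.), CH2Cl2, 0 °C → rt, evaporate; then 6 (1.0 equiv), Et3N (2.5 equiv), CH2Cl2, 0 °C → rt
Reagents that add atoms: none
Why: Acid chloride formation and N-acylation of the secondary amine should install the N5 acyl group, since the carbamate N–H and the terminal alkyne do not react and the acid has no sensitive α-centre.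

Step 4
Reactants: 3 3-[3,4-bis(benzyloxy)phenyl]propanoic acid; 9 N1-benzylpropane-1,3-diamine
Product: 11 N-[3-(benzylamino)propyl]-3-[3,4-bis(benzyloxy)phenyl]propanamide, via acyl imidazole 10 (not isolated)
Conditions: 3, CDI (1.05 equiv), THF, rt, 1 h; then added to 9 (1.3 equiv), THF, −10 °C → rt
Reagents that add atoms: none
Why: CDI activation and chemoselective aminolysis, in which the mild acyl imidazole should acylate the unhindered primary amine much faster than the N-benzyl secondary amine, so that N14 is acylated and N10 stays free.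

Step 5
Reactants: 8 benzyl {3-[{3-[3,4-bis(benzyloxy)phenyl]propanoyl}(prop-2-yn-1-yl)amino]propyl}carbamate; 11 N-[3-(benzylamino)propyl]-3-[3,4-bis(benzyloxy)phenyl]propanamide; 12 formaldehyde (as paraformaldehyde)
Product: 15 N1-benzyloxycarbonyl-N10-benzyl-N5,N14-bis{3-[3,4-bis(benzyloxy)phenyl]propanoyl}-7,8-didehydrospermine (C7≡C8 triple bond), via hemiaminal 13 (not isolated), via copper acetylide 14 (not isolated)
Conditions: 8 (1.0 equiv), 11 (1.1 equiv), 12 (1.3 equiv), CuBr (10 mol %), 1,4-dioxane, 80 °C, Ar
Reagents that add atoms: none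
Why: Amine 11 condenses at N10 with formaldehyde to hemiaminal 13, which ionises to an N-benzyl methyleneiminium ion, while CuBr π-complexes the terminal alkyne of 8 and, with the amine as base, gives the monovalent copper acetylide 14; addition of 14 to the iminium carbon forges C8–C9, the C9–N10 bond having been made in the condensation, and releases the catalyst. The closest known reaction type is the copper-catalysed alkyne–aldehyde–amine Mannich (A3) coupling with formaldehyde, which is well established for N-propargyl amides and lactams with dialkylamines. No ring is closed and no stereocentre is formed. The step needs chemoselectivity among three N–H groups and cross-selectivity between the halves: only N10 is basic enough to form an iminium ion (the N14 amide and the N1 carbamate are not), only 8 carries an acidic alkyne C–H, and the tertiary amide at N5 cannot cyclise onto the activated alkyne, so the halves can only join head to tail. Argon excludes oxidative alkyne homocoupling, and since the acetylide addition is irreversible, any reversible aminal formation at the N14 amide should drain into 15.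

Step 6
Reactants: 15 N1-benzyloxycarbonyl-N10-benzyl-N5,N14-bis{3-[3,4-bis(benzyloxy)phenyl]propanoyl}-7,8-didehydrospermine
Product: 17 kukoamine B, via saturated benzyl-protected spermine 16 (not isolated)
Conditions: H2 (1 atm), 20% Pd(OH)2/C, iPrOH/THF 1:1, rt, until the alkyne is saturated; then AcOH (5 equiv), H2 (4 bar), rt → 40 °C; filter (Celite, Ar); weakly basic anion-exchange resin (free-base form), degassed MeOH; evaporate
Reagents that add atoms: none
Why: Heterogeneous catalytic hydrogenation should first saturate the C7≡C8 triple bond under neutral conditions, after which hydrogenolysis cleaves the four aryl benzyl ethers, the N10-benzyl group and the Cbz group (the carbamic acid loses CO2), while amide and alkyl C–N bonds persist.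

**Compound list**
1 | 3-(3,4-dihydroxyphenyl)propanoic acid | OC(=O)CCc1ccc(O)c(O)c1 | starting material
2 | benzyl 3-[3,4-bis(benzyloxy)phenyl]propanoate | O=C(CCc1ccc(OCc2ccccc2)c(OCc2ccccc2)c1)OCc1ccccc1 | intermediate
3 | 3-[3,4-bis(benzyloxy)phenyl]propanoic acid | OC(=O)CCc1ccc(OCc2ccccc2)c(OCc2ccccc2)c1 | intermediate
4 | prop-2-yn-1-amine | C#CCN | starting material
5 | benzyl (3-bromopropyl)carbamate | BrCCCNC(=O)OCc1ccccc1 | starting material
6 | benzyl {3-[(prop-2-yn-1-yl)amino]propyl}carbamate | C#CCNCCCNC(=O)OCc1ccccc1 | intermediate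
7 | 3-[3,4-bis(benzyloxy)phenyl]propanoyl chloride | ClC(=O)CCc1ccc(OCc2ccccc2)c(OCc2ccccc2)c1 | intermediate
8 | benzyl {3-[{3-[3,4-bis(benzyloxy)phenyl]propanoyl}(prop-2-yn-1-yl)amino]propyl}carbamate | C#CCN(CCCNC(=O)OCc1ccccc1)C(=O)CCc1ccc(OCc2ccccc2)c(OCc2ccccc2)c1 | intermediate
9 | N1-benzylpropane-1,3-diamine | NCCCNCc1ccccc1 | starting material
10 | 3-[3,4-bis(benzyloxy)phenyl]-1-(1H-imidazol-1-yl)propan-1-one | O=C(CCc1ccc(OCc2ccccc2)c(OCc2ccccc2)c1)n1ccnc1 | intermediate
11 | N-[3-(benzylamino)propyl]-3-[3,4-bis(benzyloxy)phenyl]propanamide | O=C(CCc1ccc(OCc2ccccc2)c(OCc2ccccc2)c1)NCCCNCc1ccccc1 | intermediate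
12 | formaldehyde (used as paraformaldehyde) | C=O | starting material
13 | N-{3-[benzyl(hydroxymethyl)amino]propyl}-3-[3,4-bis(benzyloxy)phenyl]propanamide | OCN(Cc1ccccc1)CCCNC(=O)CCc1ccc(OCc2ccccc2)c(OCc2ccccc2)c1 | intermediate
14 | monovalent copper acetylide of 8 | [Cu]C#CCN(CCCNC(=O)OCc1ccccc1)C(=O)CCc1ccc(OCc2ccccc2)c(OCc2ccccc2)c1 | intermediate
15 | benzyl {3-[{4-[benzyl(3-{3-[3,4-bis(benzyloxy)phenyl]propanamido}propyl)amino]but-2-yn-1-yl}{3-[3,4-bis(benzyloxy)phenyl]propanoyl}amino]propyl}carbamate | O=C(OCc1ccccc1)NCCCN(CC#CCN(Cc1ccccc1)CCCNC(=O)CCc1ccc(OCc2ccccc2)c(OCc2ccccc2)c1)C(=O)CCc1ccc(OCc2ccccc2)c(OCc2ccccc2)c1 | intermediate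
16 | benzyl {3-[{4-[benzyl(3-{3-[3,4-bis(benzyloxy)phenyl]propanamido}propyl)amino]butyl}{3-[3,4-bis(benzyloxy)phenyl]propanoyl}amino]propyl}carbamate | O=C(OCc1ccccc1)NCCCN(CCCCN(Cc1ccccc1)CCCNC(=O)CCc1ccc(OCc2ccccc2)c(OCc2ccccc2)c1)C(=O)CCc1ccc(OCc2ccccc2)c(OCc2ccccc2)c1 | intermediate
17 | kukoamine B, N5,N14-bis[3-(3,4-dihydroxyphenyl)propanoyl]spermine (numbered from the free NH2) | NCCCN(CCCCNCCCNC(=O)CCc1ccc(O)c(O)c1)C(=O)CCc1ccc(O)c(O)c1 | target

Total step count: 6. Longest linear sequence: 4 (steps 1, 3, 5, 6).

Steps most likely to fail: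

Step 5. The methyleneiminium ion may be diverted before the acetylide reaches it, by capture through the N14 amide N–H to a cyclic N-acyl aminal that reopens too slowly, or the acetylide may form sluggishly and dimerise oxidatively if air enters. The fallback sets out from 11 and comes back at 15, and brings in the four-carbon unit ready-made by two SN2 displacements instead of a C–C coupling. Amine 11 would be N-alkylated with 1,4-dichlorobut-2-yne (5 equiv, K2CO3, MeCN, 0 °C → rt) to N-{3-[benzyl(4-chlorobut-2-yn-1-yl)amino]propyl}-3-[3,4-bis(benzyloxy)phenyl]propanamide F1. The chloride would be displaced by commercial benzyl (3-aminopropyl)carbamate (3 equiv, K2CO3, NaI cat., MeCN) to the secondary amine benzyl {3-[(4-{benzyl[3-({3-[3,4-bis(benzyloxy)phenyl]propanoyl}amino)propyl]amino}but-2-yn-1-yl)amino]propyl}carbamate F2. Acylation of F2 at N5 with acid chloride 7 (Et3N, CH2Cl2, 0 °C) would give 15.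

Step 6. The propargylic or allylic C9–N10 bond may be cleaved hydrogenolytically on Pd(OH)2/C before saturation is complete, or the N-debenzylation may stall through amine poisoning of the catalyst. The fallback sets out from 15 and comes back at 16. The triple bond would be saturated without a metal surface by diimide transfer hydrogenation (2-nitrobenzenesulfonyl hydrazide in repeated charges, Et3N, CH2Cl2, rt) and 16 would be isolated. It would then be submitted to hydrogenolysis only (20% Pd(OH)2/C, H2, iPrOH/THF/AcOH) to reach 17. No new compound arises.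

Step 4. Acylation may compete at the secondary benzylamine nitrogen or occur twice, giving regioisomers that are hard to separate. The fallback sets out from 10 and comes back at 11. Acyl imidazole 10 would be added to a tenfold excess of propane-1,3-diamine (THF, 0 °C) to give N-(3-aminopropyl)-3-[3,4-bis(benzyloxy)phenyl]propanamide F3. Stepwise reductive amination with benzaldehyde (1.0 equiv, MeOH, 3 Å MS, rt) would pass through the (E)-benzaldimine of F3, F4, and reduction with NaBH4 (0 °C) would install the N-benzyl group to give 11.

**Further compounds**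
F1 | step 5 | N-{3-[benzyl(4-chlorobut-2-yn-1-yl)amino]propyl}-3-[3,4-bis(benzyloxy)phenyl]propanamide | ClCC#CCN(Cc1ccccc1)CCCNC(=O)CCc1ccc(OCc2ccccc2)c(OCc2ccccc2)c1
F2 | step 5 | benzyl {3-[(4-{benzyl[3-({3-[3,4-bis(benzyloxy)phenyl]propanoyl}amino)propyl]amino}but-2-yn-1-yl)amino]propyl}carbamate | O=C(OCc1ccccc1)NCCCNCC#CCN(Cc1ccccc1)CCCNC(=O)CCc1ccc(OCc2ccccc2)c(OCc2ccccc2)c1
F0 | step 6 | none | none
F3 | step 4 | N-(3-aminopropyl)-3-[3,4-bis(benzyloxy)phenyl]propanamide | NCCCNC(=O)CCc1ccc(OCc2ccccc2)c(OCc2ccccc2)c1
F4 | step 4 | N-{3-[(E)-benzylideneamino]propyl}-3-[3,4-bis(benzyloxy)phenyl]propanamide | c1ccccc1/C=N/CCCNC(=O)CCc1ccc(OCc2ccccc2)c(OCc2ccccc2)c1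
A1 | direct plan | benzyl {3-[(tert-butoxycarbonyl)amino]propyl}(4-oxobutyl)carbamate | CC(C)(C)OC(=O)NCCCN(CCCC=O)C(=O)OCc1ccccc1
A2 | direct plan | N1,N9-bis(benzyloxycarbonyl)-N12-(tert-butoxycarbonyl)spermine | CC(C)(C)OC(=O)NCCCN(CCCCNCCCNC(=O)OCc1ccccc1)C(=O)OCc1ccccc1
A3 | direct plan | (E)-3-[3,4-bis(benzyloxy)phenyl]prop-2-enoic acid | OC(=O)/C=C/c1ccc(OCc2ccccc2)c(OCc2ccccc2)c1
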